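**Plan**
Cuts, in retrosynthetic order: the eight O–CH3 bonds (all phenols travel as methyl ethers), the C6–vinyl bond of unit A (Heck), C2–C3 of ring A, the C3–C6' bond between the units (aryllithium + aldehyde), C2'–C3' of ring B, and the C3'–aryl bond (Grignard + aldehyde).
Enabling feature: in ring B (O1'–C2'–C3'–C3a'–C7a') C2' is an ether carbon that is also benzylic to the 4-oxyphenyl ring, and it lies next to the diarylmethine C3'. The C2'–C3' bond therefore equals a diaryl carbene at C3' plus a C–H bond of a 4-methoxybenzyl ether on O1'. Ring A repeats this pattern at C2–C3.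
Forward: one aldehyde (4) is used twice. It first takes up the 3,5-dimethoxyphenyl group and is closed to ring B (step 7). The resulting bromide is lithiated, added to a second portion of 4 and closed to ring A (step 12). The last bromide then carries the stilbene (step 14) and all ethers are cleaved at the end (step 15).
Stereochemistry: C3' and C3 come from the chiral dirhodium catalyst. The same antipode serves both times, because both rings have the same absolute sense (all four centres S). C2' and C2 are brought to trans by acid equilibration, and the E alkene comes from the Heck syn-insertion/syn-elimination.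

Key step: step 7

Assumption: the S-configured phthalimido-adamantylacetate catalyst is taken to give (3S) with this di-ortho-substituted carbene. Both antipodes are commercial, so if an anomalous-dispersion X-ray check on bromide 12 should show the opposite sense, Rh2(R-PTAD)4 replaces it in steps 7 and 12 and nothing else changes.

Step 1
Reactants: 1 4-bromo-2,6-dimethoxybenzaldehyde
Product: 2 4-bromo-2-hydroxy-6-methoxybenzaldehyde
Conditions: BCl3 (1.1 equiv), CH2Cl2, −78 → 0 °C; then H2O
Reagents that add atoms: none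
Why: Chelation-directed ether cleavage, in which boron bridges the aldehyde oxygen and one neighbouring methoxy oxygen in a six-membered chelate, chloride takes that methyl group, and the aryloxyboron chelate so formed ties up the carbonyl group and protects the second ortho ether at this stoichiometry and temperature.

Step 2
Reactants: 2 4-bromo-2-hydroxy-6-methoxybenzaldehyde; 3 4-methoxybenzyl chloride
Product: 4 4-bromo-2-methoxy-6-[(4-methoxybenzyl)oxy]benzaldehyde
Conditions: K2CO3, n-Bu4NI (cat.), DMF, 60 °C
Reagents that add atoms: 4-methoxybenzyl chloride (compound 3), COc1ccc(CCl)cc1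
Why: Williamson ether synthesis of a salicylaldehyde-type phenoxide with a reactive benzylic chloride, which puts in place the OCH2Ar unit whose carbon becomes C2' in one portion of the material and C2 in the other.

Step 3
Reactants: 5 1-bromo-3,5-dimethoxybenzene; 4 4-bromo-2-methoxy-6-[(4-methoxybenzyl)oxy]benzaldehyde
Product: 7 [4-bromo-2-methoxy-6-(4-methoxybenzyloxy)phenyl](3,5-dimethoxyphenyl)methanol (racemic), via 3,5-dimethoxyphenylmagnesium bromide 6 (not isolated)
Conditions: 5, Mg, I2 (cat.), THF, reflux; then 4, THF, 0 °C → rt; H2O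
Reagents that add atoms: none
Why: Grignard addition to an aldehyde, in which the aryl bromide of 4 does not exchange with an arylmagnesium halide at this temperature and the new carbinol centre is erased in step 4, so no stereocontrol is needed.

Step 4
Reactants: 7 [4-bromo-2-methoxy-6-(4-methoxybenzyloxy)phenyl](3,5-dimethoxyphenyl)methanol
Product: 8 [4-bromo-2-methoxy-6-(4-methoxybenzyloxy)phenyl](3,5-dimethoxyphenyl)methanone
Conditions: Dess–Martin periodinane, CH2Cl2, rt
Reagents that add atoms: none
Why: Dess–Martin oxidation of a secondary diaryl carbinol under near-neutral conditions, which spare the oxidisable 4-methoxybenzyl ether that quinone or cerium oxidants would attack.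

Step 5
Reactants: 8 [4-bromo-2-methoxy-6-(4-methoxybenzyloxy)phenyl](3,5-dimethoxyphenyl)methanone
Product: 9 hydrazone of ketone 8 (E/Z mixture)
Conditions: N2H4·H2O (large excess), AcOH (cat.), n-BuOH, 120 °C, sealed tube
Reagents that add atoms: hydrazine (used as the monohydrate), NN
Why: Acid-catalysed hydrazone condensation, driven by excess hydrazine and heat because two ortho alkoxy groups shield the carbonyl carbon, while the same crowding makes azine formation unlikely and the C=N geometry is lost in step 6.

Step 6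
Reactants: 9 hydrazone of ketone 8
Product: 10 [4-bromo-2-methoxy-6-(4-methoxybenzyloxy)phenyl](3,5-dimethoxyphenyl)diazomethane
Conditions: activated MnO2, CH2Cl2, 0 °C → rt, dark; filtration through Celite, used at once
Reagents that add atoms: none
Why: Dehydrogenation of a diaryl ketone hydrazone to the diaryldiazomethane with activated manganese dioxide, a mild heterogeneous oxidation that leaves benzylic ethers alone and whose solid residue is filtered off before the rhodium catalyst is added.

Step 7
Reactants: 10 [4-bromo-2-methoxy-6-(4-methoxybenzyloxy)phenyl](3,5-dimethoxyphenyl)diazomethane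
Product: 12 (2S,3S)-6-bromo-3-(3,5-dimethoxyphenyl)-4-methoxy-2-(4-methoxyphenyl)-2,3-dihydrobenzofuran (trans ring-B bromide), via cis ring-B bromide 11 (not isolated)
Conditions: Rh2(S-PTAD)4 (1 mol %), 4 Å MS, CH2Cl2, 0 °C → rt; then CF3CO2H, 0 °C → rt, same flask
Reagents that add atoms: none
Why: The catalyst expels nitrogen from 10 and gives a rhodium carbene at C3' whose two electron-rich aryl groups temper its electrophilicity enough to hold back azine and dimer formation while leaving it reactive toward a hydridic C–H bond. The closest known reaction type is the dirhodium-catalysed intramolecular C–H insertion of donor/donor diaryl carbenes into benzylic ethers, which delivers 2,3-diaryl-2,3-dihydrobenzofurans. Ring B closes as a 1,5-insertion: an OCH2 hydrogen five atoms from the carbene carbon moves to C3' in a hydride-like, asynchronous but concerted event while C2'–C3' forms, so the five-membered ring O1'–C2'–C3'–C3a'–C7a' arises in one step. C3' is fixed by the chiral adamantylglycinate ligand pocket, which decides the carbene face that accepts the hydrogen, and the compact transition state should first place the two aryl groups cis (11). C2' is then set thermodynamically, because trifluoroacetic acid reversibly ionises C2'–O1' to a 4-methoxybenzylic cation that recloses on the face away from the C3' aryl group and leaves C3' untouched. The step needs site selectivity between the two ortho alkoxy groups, and the substrate secures it because the benzylic C–H bond, activated by both the oxygen and the p-anisyl ring, is much the better hydride donor than a C–H bond of the methyl ether.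

Step 8
Reactants: 12 trans ring-B bromide; 4 4-bromo-2-methoxy-6-[(4-methoxybenzyl)oxy]benzaldehyde
Product: 14 [4-bromo-2-methoxy-6-(4-methoxybenzyloxy)phenyl][(2S,3S)-3-(3,5-dimethoxyphenyl)-4-methoxy-2-(4-methoxyphenyl)-2,3-dihydrobenzofuran-6-yl]methanol (both carbinol epimers), via ring-B aryllithium 13 (not isolated)
Conditions: n-BuLi (1.05 equiv), THF, −78 °C; then 4, −78 → −20 °C; H2O
Reagents that add atoms: none
Why: Bromine–lithium exchange outruns deprotonation of C2'–H or C3'–H at −78 °C, and the aryllithium then undergoes 1,2-addition to the aldehyde faster than it exchanges with the aryl bromide of 4, the new carbinol centre being removed in step 9.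

Step 9
Reactants: 14 diaryl carbinol
Product: 15 [4-bromo-2-methoxy-6-(4-methoxybenzyloxy)phenyl][(2S,3S)-3-(3,5-dimethoxyphenyl)-4-methoxy-2-(4-methoxyphenyl)-2,3-dihydrobenzofuran-6-yl]methanone
Conditions: Dess–Martin periodinane, CH2Cl2, rt
Reagents that add atoms: none
Why: Dess–Martin oxidation as in step 4, which merges both carbinol epimers into one ketone and touches neither the 4-methoxybenzyl ether nor the benzylic C–H bonds of ring B.

Step 10
Reactants: 15 diaryl ketone
Product: 16 hydrazone of ketone 15 (E/Z mixture)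
Conditions: N2H4·H2O (large excess), AcOH (cat.), n-BuOH, 120 °C, sealed tube
Reagents that add atoms: hydrazine (used as the monohydrate), NN
Why: The same hydrazone condensation as in step 5 on a carbonyl group with the same local environment, under conditions too weakly basic to epimerise the diarylmethine C3'.

Step 11
Reactants: 16 hydrazone of ketone 15
Product: 17 [4-bromo-2-methoxy-6-(4-methoxybenzyloxy)phenyl][(2S,3S)-3-(3,5-dimethoxyphenyl)-4-methoxy-2-(4-methoxyphenyl)-2,3-dihydrobenzofuran-6-yl]diazomethane
Conditions: activated MnO2, CH2Cl2, 0 °C → rt, dark; filtration through Celite, used at once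
Reagents that add atoms: none
Why: Manganese dioxide dehydrogenation of a diaryl ketone hydrazone as in step 6, short and cold enough not to dehydrogenate ring B to a benzofuran.

Step 12
Reactants: 17 diaryldiazomethane
Product: 19 (2S,3S,2'S,3'S)-6-bromo-3'-(3,5-dimethoxyphenyl)-4,4'-dimethoxy-2,2'-bis(4-methoxyphenyl)-2,3,2',3'-tetrahydro-3,6'-bibenzofuran (both rings trans), via cis-ring-A bromide 18 (not isolated)
Conditions: Rh2(S-PTAD)4 (1 mol %), 4 Å MS, CH2Cl2, 0 °C → rt; then CF3CO2H, 0 °C → rt, same flask
Reagents that add atoms: none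
Why: The donor/donor carbene 1,5-C–H insertion of step 7 closes ring A, with C3 set by the catalyst because the stereocentres of ring B lie too far from the carbene carbon to interfere, and the acid equilibration moves C2 to the trans position while ring B, already trans, only returns to itself.

Step 13
Reactants: 20 2,4-dimethoxybenzaldehyde
Product: 21 2,4-dimethoxystyrene
Conditions: Ph3PCH3Br, KOt-Bu, THF, 0 °C → rt
Reagents that add atoms: methyltriphenylphosphonium bromide, C[P+](c1ccccc1)(c1ccccc1)c1ccccc1.[Br-]
Why: Wittig methylenation of an electron-rich benzaldehyde with the non-stabilised ylide, which gives the terminal styrene without any question of geometry.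

Step 14
Reactants: 19 bis(dihydrobenzofuran) bromide; 21 2,4-dimethoxystyrene
Product: 22 (2S,3S,2'S,3'S)-6-[(E)-2-(2,4-dimethoxyphenyl)ethenyl]-3'-(3,5-dimethoxyphenyl)-4,4'-dimethoxy-2,2'-bis(4-methoxyphenyl)-2,3,2',3'-tetrahydro-3,6'-bibenzofuran (octamethyl ether of the target)
Conditions: Pd(OAc)2 (cat.), P(o-tol)3 (cat.), Et3N, DMF, 100 °C
Reagents that add atoms: none
Why: Mizoroki–Heck reaction, in which oxidative addition into the only C–Br bond, syn-insertion at the unsubstituted styrene terminus and syn-β-hydride elimination should give the E-stilbene, and the amine base is too weak to disturb C3–H or C3'–H.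

Step 15
Reactants: 22 octamethyl ether
Product: 23 (2S,3S,2'S,3'S)-6-[(E)-2-(2,4-dihydroxyphenyl)ethenyl]-3'-(3,5-dihydroxyphenyl)-2,2'-bis(4-hydroxyphenyl)-2,3,2',3'-tetrahydro-3,6'-bibenzofuran-4,4'-diol (CNP0186204.1)
Conditions: BBr3 (excess), CH2Cl2, −78 °C → rt; then ice-water
Reagents that add atoms: none
Why: Boron tribromide cleavage of aryl methyl ethers, a usual closing step for permethylated stilbenoid oligomers, in which any ionisation of C2–O1 or C2'–O1' is reversible and leads back to the trans rings, and the styryl group at C6 has no arene within reach for a Friedel–Crafts ring closure.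

**Compound list**
1 | 4-bromo-2,6-dimethoxybenzaldehyde | COc1cc(Br)cc(OC)c1C=O | starting material
2 | 4-bromo-2-hydroxy-6-methoxybenzaldehyde | COc1cc(Br)cc(O)c1C=O | intermediate
3 | 4-methoxybenzyl chloride | COc1ccc(CCl)cc1 | starting material
4 | 4-bromo-2-methoxy-6-[(4-methoxybenzyl)oxy]benzaldehyde | COc1ccc(COc2cc(Br)cc(OC)c2C=O)cc1 | intermediate
5 | 1-bromo-3,5-dimethoxybenzene | COc1cc(Br)cc(OC)c1 | starting material
6 | 3,5-dimethoxyphenylmagnesium bromide | COc1cc([Mg]Br)cc(OC)c1 | intermediate
7 | [4-bromo-2-methoxy-6-(4-methoxybenzyloxy)phenyl](3,5-dimethoxyphenyl)methanol, racemic | OC(c1cc(OC)cc(OC)c1)c1c(OC)cc(Br)cc1OCc1ccc(OC)cc1 | intermediate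
8 | [4-bromo-2-methoxy-6-(4-methoxybenzyloxy)phenyl](3,5-dimethoxyphenyl)methanone | O=C(c1cc(OC)cc(OC)c1)c1c(OC)cc(Br)cc1OCc1ccc(OC)cc1 | intermediate
9 | hydrazone of 8, E/Z mixture | NN=C(c1cc(OC)cc(OC)c1)c1c(OC)cc(Br)cc1OCc1ccc(OC)cc1 | intermediate
10 | [4-bromo-2-methoxy-6-(4-methoxybenzyloxy)phenyl](3,5-dimethoxyphenyl)diazomethane | [N-]=[N+]=C(c1cc(OC)cc(OC)c1)c1c(OC)cc(Br)cc1OCc1ccc(OC)cc1 | intermediate
11 | (2R,3S)-6-bromo-3-(3,5-dimethoxyphenyl)-4-methoxy-2-(4-methoxyphenyl)-2,3-dihydrobenzofuran, cis | Brc1cc(OC)c2c(c1)O[C@@H](c1ccc(OC)cc1)[C@H]2c1cc(OC)cc(OC)c1 | intermediate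
12 | (2S,3S)-6-bromo-3-(3,5-dimethoxyphenyl)-4-methoxy-2-(4-methoxyphenyl)-2,3-dihydrobenzofuran, trans | Brc1cc(OC)c2c(c1)O[C@H](c1ccc(OC)cc1)[C@H]2c1cc(OC)cc(OC)c1 | intermediate
13 | (2S,3S)-3-(3,5-dimethoxyphenyl)-4-methoxy-2-(4-methoxyphenyl)-2,3-dihydrobenzofuran-6-yllithium | [Li]c1cc(OC)c2c(c1)O[C@H](c1ccc(OC)cc1)[C@H]2c1cc(OC)cc(OC)c1 | intermediate
14 | carbinol joining ring-A aryl and ring-B unit, both carbinol epimers | OC(c1cc(OC)c2c(c1)O[C@H](c1ccc(OC)cc1)[C@H]2c1cc(OC)cc(OC)c1)c1c(OC)cc(Br)cc1OCc1ccc(OC)cc1 | intermediate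
15 | ketone from 14 | O=C(c1cc(OC)c2c(c1)O[C@H](c1ccc(OC)cc1)[C@H]2c1cc(OC)cc(OC)c1)c1c(OC)cc(Br)cc1OCc1ccc(OC)cc1 | intermediate
16 | hydrazone of 15, E/Z mixture | NN=C(c1cc(OC)c2c(c1)O[C@H](c1ccc(OC)cc1)[C@H]2c1cc(OC)cc(OC)c1)c1c(OC)cc(Br)cc1OCc1ccc(OC)cc1 | intermediate
17 | diaryldiazomethane from 16 | [N-]=[N+]=C(c1cc(OC)c2c(c1)O[C@H](c1ccc(OC)cc1)[C@H]2c1cc(OC)cc(OC)c1)c1c(OC)cc(Br)cc1OCc1ccc(OC)cc1 | intermediate
18 | (2R,3S,2'S,3'S)-bibenzofuran bromide, ring A cis, ring B trans | COc1ccc([C@@H]2Oc3cc(Br)cc(OC)c3[C@@H]2c2cc(OC)c3c(c2)O[C@H](c2ccc(OC)cc2)[C@H]3c2cc(OC)cc(OC)c2)cc1 | intermediate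
19 | (2S,3S,2'S,3'S)-6-bromo-3'-(3,5-dimethoxyphenyl)-4,4'-dimethoxy-2,2'-bis(4-methoxyphenyl)-2,3,2',3'-tetrahydro-3,6'-bibenzofuran | COc1ccc([C@H]2Oc3cc(Br)cc(OC)c3[C@@H]2c2cc(OC)c3c(c2)O[C@H](c2ccc(OC)cc2)[C@H]3c2cc(OC)cc(OC)c2)cc1 | intermediate
20 | 2,4-dimethoxybenzaldehyde | COc1ccc(C=O)c(OC)c1 | starting material
21 | 2,4-dimethoxystyrene | C=Cc1ccc(OC)cc1OC | intermediate
22 | octamethyl ether of the target, E alkene | COc1ccc([C@H]2Oc3cc(/C=C/c4ccc(OC)cc4OC)cc(OC)c3[C@@H]2c2cc(OC)c3c(c2)O[C@H](c2ccc(OC)cc2)[C@H]3c2cc(OC)cc(OC)c2)cc1 | intermediate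
23 | CNP0186204.1, (2S,3S,2'S,3'S), E alkene | Oc1ccc([C@H]2Oc3cc(/C=C/c4ccc(O)cc4O)cc(O)c3[C@@H]2c2cc(O)c3c(c2)O[C@H](c2ccc(O)cc2)[C@H]3c2cc(O)cc(O)c2)cc1 | target

**Count**
Total steps: 15. Longest linear sequence: 14 steps (1 → 2 → 4 → 7 → 8 → 9 → 10 → 12 → 14 → 15 → 16 → 17 → 19 → 22 → 23, that is steps 1–12, 14 and 15). Step 13 is a one-step side branch.

**Steps most likely to fail**

Step 5 (the same operation returns in step 10). The condensation may stall, because the carbonyl carbon is shielded by two ortho alkoxy groups and deactivated by their donation. Harsher forcing may begin to cleave the benzylic ether. The fallback sets out from ketone 8 and changes the electrophile. Thionation with Lawesson's reagent (toluene, 100 °C) should give the diaryl thioketone F1. Its C=S bond accepts nitrogen nucleophiles far more readily than the C=O bond does. Hydrazine hydrate in THF/EtOH at room temperature then replaces sulfur, and the route is rejoined at hydrazone 9.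

Step 7 (the same reaction type returns in step 12). Three processes could interfere.
- The hindered carbene may be diverted into azine formation or capture by adventitious water or oxygen before it reaches the C–H bond.
- The twisted di-ortho-substituted aryl group may weaken enantiofacial discrimination in the ligand pocket.
- Prolonged acid may erode C3' through reversible proton loss from the ring-opened cation.

The fallback sets out from ketone 8 and closes ring B through C2'–O1' instead.
- Corey–Chaykovsky methylenation (Me3SI, NaH, DMSO/THF) should give the 2,2-diaryloxirane F2.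
- ZnI2 in toluene should trigger a Meinwald rearrangement to the diarylacetaldehyde F3.
- 4-Methoxyphenylmagnesium bromide (THF, −78 → 0 °C) should add to give the 1,2,2-triarylethanol F4.
- CF3CO2H with anisole as cation trap (CH2Cl2, 0 °C) should remove the 4-methoxybenzyl group and ionise the benzylic alcohol, after which the freed phenol captures the cation anti to the C3' aryl group.

This delivers the racemic trans bromide, that is 12 together with the (2R,3R) enantiomer F5. Preparative chromatography on a chiral stationary phase returns to the route at 12.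

Step 15. Hydrogen bromide formed during the reaction or the quench may protonate the very electron-rich 2,4-dioxygenated stilbene and start oligomerisation. Cleavage of eight ethers may also stop short, and bromide may trap a ring-opened benzylic cation irreversibly. The fallback sets out from bromide 19 and removes the methyl groups before the alkene exists.
- BBr3 (CH2Cl2, −78 °C → rt) should give the hexaphenol bromide F6.
- TBSCl and imidazole in DMF should give the hexakis(silyl ether) F7.
- In parallel, commercial 2,4-dihydroxybenzaldehyde is silylated to 2,4-bis(tert-butyldimethylsilyloxy)benzaldehyde F8 and methylenated (Ph3PCH3Br, KOt-Bu, THF) to 2,4-bis(tert-butyldimethylsilyloxy)styrene F9.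
- Heck coupling of the two (Pd(OAc)2, P(o-tol)3, Et3N, toluene, 90 °C) should give the octakis(silyl ether) F10.
- Et3N·3HF in THF at 0 °C → rt frees all phenols under nearly neutral conditions and reaches target 23.

**Further compounds**
F1 | step 5 | [4-bromo-2-methoxy-6-(4-methoxybenzyloxy)phenyl](3,5-dimethoxyphenyl)methanethione | S=C(c1cc(OC)cc(OC)c1)c1c(OC)cc(Br)cc1OCc1ccc(OC)cc1
F2 | step 7 | 2-[4-bromo-2-methoxy-6-(4-methoxybenzyloxy)phenyl]-2-(3,5-dimethoxyphenyl)oxirane, racemic | COc1ccc(COc2cc(Br)cc(OC)c2C2(CO2)c2cc(OC)cc(OC)c2)cc1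
F3 | step 7 | 2-[4-bromo-2-methoxy-6-(4-methoxybenzyloxy)phenyl]-2-(3,5-dimethoxyphenyl)acetaldehyde, racemic | O=CC(c1cc(OC)cc(OC)c1)c1c(OC)cc(Br)cc1OCc1ccc(OC)cc1
F4 | step 7 | 2-[4-bromo-2-methoxy-6-(4-methoxybenzyloxy)phenyl]-2-(3,5-dimethoxyphenyl)-1-(4-methoxyphenyl)ethanol, diastereomer mixture | OC(c1ccc(OC)cc1)C(c1cc(OC)cc(OC)c1)c1c(OC)cc(Br)cc1OCc1ccc(OC)cc1
F5 | step 7 | (2R,3R)-6-bromo-3-(3,5-dimethoxyphenyl)-4-methoxy-2-(4-methoxyphenyl)-2,3-dihydrobenzofuran, enantiomer of 12 | Brc1cc(OC)c2c(c1)O[C@@H](c1ccc(OC)cc1)[C@@H]2c1cc(OC)cc(OC)c1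
F6 | step 15 | (2S,3S,2'S,3'S)-6-bromo-3'-(3,5-dihydroxyphenyl)-2,2'-bis(4-hydroxyphenyl)-2,3,2',3'-tetrahydro-3,6'-bibenzofuran-4,4'-diol | Oc1ccc([C@H]2Oc3cc(Br)cc(O)c3[C@@H]2c2cc(O)c3c(c2)O[C@H](c2ccc(O)cc2)[C@H]3c2cc(O)cc(O)c2)cc1
F7 | step 15 | hexakis(tert-butyldimethylsilyl) ether of F6 | CC(C)(C)[Si](C)(C)Oc1ccc([C@H]2Oc3cc(Br)cc(O[Si](C)(C)C(C)(C)C)c3[C@@H]2c2cc(O[Si](C)(C)C(C)(C)C)c3c(c2)O[C@H](c2ccc(O[Si](C)(C)C(C)(C)C)cc2)[C@H]3c2cc(O[Si](C)(C)C(C)(C)C)cc(O[Si](C)(C)C(C)(C)C)c2)cc1
F8 | step 15 | 2,4-bis(tert-butyldimethylsilyloxy)benzaldehyde | O=Cc1ccc(O[Si](C)(C)C(C)(C)C)cc1O[Si](C)(C)C(C)(C)C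
F9 | step 15 | 2,4-bis(tert-butyldimethylsilyloxy)styrene | C=Cc1ccc(O[Si](C)(C)C(C)(C)C)cc1O[Si](C)(C)C(C)(C)C
F10 | step 15 | octakis(tert-butyldimethylsilyl) ether of 23 | CC(C)(C)[Si](C)(C)Oc1ccc([C@H]2Oc3cc(/C=C/c4ccc(O[Si](C)(C)C(C)(C)C)cc4O[Si](C)(C)C(C)(C)C)cc(O[Si](C)(C)C(C)(C)C)c3[C@@H]2c2cc(O[Si](C)(C)C(C)(C)C)c3c(c2)O[C@H](c2ccc(O[Si](C)(C)C(C)(C)C)cc2)[C@H]3c2cc(O[Si](C)(C)C(C)(C)C)cc(O[Si](C)(C)C(C)(C)C)c2)cc1
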